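The data stem from a simulated flask on assumed constants; the scatter is artificial.

The leftover of the east run is where I started: at 4.00 h, with solid E at 0% and G at 35.7%, 64.3% of the charge was still not G.

| setting | east | south-west | flask |
|---|---|---|---|
| E | 0.28 M | 1.1 M | 0.57 M |
| X | 1.05 equiv | 1.05 equiv | 1.05 equiv |
| remark | run made earlier | run made earlier |  |
| time |  |  | 6.0 h |

| run | time / h | E / % | G / % |
|---|---|---|---|
| east | 0.200 | 78.6 | 0 |
| east | 0.500 | 53.3 | 1.8 |
| east | 1.00 | 23.7 | 6.8 |
| east | 1.50 | 3.2 | 13.1 |
| east | 2.00 | 0.4 | 18.9 |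
| east | 3.00 | 0 | 29.1 |
| east | 4.00 | 0 | 35.7 |
| south-west | 0.500 | 87.8 | 2.0 |
| south-west | 1.00 | 79.2 | 5.9 |
| south-west | 1.50 | 72.6 | 11.0 |
| south-west | 2.00 | 65.7 | 15.1 |
| south-west | 2.50 | 60.1 | 20.0 |
| south-west | 3.00 | 53.5 | 24.1 |
| south-west | 4.00 | 43.9 | 30.9 |

(each reading ± 0.3 percentage points)

- at the start none of E is in solution
- a reading or a percentage of Q counts all its forms, free or not

- E at 6.0 h, in percent of the E charged (only what is still solid)
- G at 6.0 h, in percent of the E charged
- Q at 6.0 h, in percent of the E charged
- L at 6.0 h, in percent of the E charged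

From 2.00 h, with solid E down to 0.4%, dissolved E and X stood nearly equal in the east run, at 1.05 equiv. So one over the share not yet G should climb straight with time, and its slope, divided by the charge, read 0.575 /M/h.

That gave 3.05 h for the flask and 6.21 h for the east run. I called this the pairing time: one over that constant and the charge, the time in which equal partners fall to half (a second-order half-life). The flask looked like the east run at twice the strength, so a dissolved molecule of E found its X sooner there.

But a molecule first waits in the solid. The south-west run had dissolved 0.301 M by 1.50 h, about half the flask's charge, so I took 1.50 h as the typical wait of a molecule in the flask. That run had dissolved 0.617 M by 4.00 h, more than the flask's charge, so I expected the flask's solid to be gone by 6.0 h. The time left, over the pairing time, put 59.6% of the flask's charge beyond dissolved E, with G below that figure because some passes on to Q and L.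

The forecast, where “solid almost disappears near 5.5–6 h”, gave E 3%, G 47%, Q 7% and L 0.7%. The flask gave E 0%, G 51.7%, Q 3.51% and L 0.732%.

    D + X → G (k = 0.600 /M/h)
    X + G → Q (k = 0.0900 /M/h)
    X + Q → L (k = 0.250 /M/h)
    Q ⇌ Z (K = 2.00, k = 0.110 /h)
    E ⇌ D, rate k5*(cs5 - [D]) while solid is left; crystals form when [D] > cs5 (solubility = 0.330 M, k = 1.00 /h)
    J ⇌ Q, rate k6*(cs6 - [Q]) while solid is left; crystals form when [Q] > cs6 (solubility = 22.0 mM, k = 2.90 /h)

In the flask, E dissolved while solid remained, standing at 25.6% with D at 44.3% at 3.00 h. At 6.00 h, with E at 0%, 56.9% of the charge lay beyond D, against my 59.6%. The neighbouring flask with 0.14 M of E has a pairing time of 12.4 h, which, with the wait set aside, puts 32.6% beyond D; there 33.8% lay beyond D at 6.00 h, and G stood at 32.7%.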